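## Retrosynthetic overview

1. The spiroketal is disconnected last: target 26 comes from alkynediol 23 by a new catalyst-controlled double hydroalkoxylation, so the acid-labile spiro centre is made in the final step and never exposed afterwards.
2. The phthalide lactone comes from carbonylative lactonisation of ortho-bromo benzylic alcohol 21; its C3 centre is set by asymmetric transfer hydrogenation of aryl ketone 19.
3. Ketone 19 comes from Weinreb amide 17 and the Grignard reagent of chloride 14.
4. Chain 14 comes from alkynylation of (S)-epoxide 11 (from (S)-epichlorohydrin) with (S)-alkyne 6 (from (S)-propylene oxide); these two chiral-pool pieces supply the two carbinol centres.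
5. Ring order: lactone ring (step 12), then oxolane ring B (methyl-bearing), then oxolane ring A (chain-bearing), both in step 14.

Assumption: compounds 1, 2, 7, 8, 15 and 16 are commercial; primed locants C1' to C14' count the side chain outward from phthalide C3; "acid A" is the (S,S)-imidodiphosphoric acid in which each phosphorus of an O=P–NH–P=O unit carries an (S)-3,3'-bis(2,4,6-triethylphenyl)-1,1'-binaphthalene-2,2'-diolate, and this antipode is taken to be the one matched to the (5S) spiro centre.

## Route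

Step 1
Reactants: 1 (S)-propylene oxide; 2 1-(trimethylsilyl)propyne
Product: 4 (2S)-6-(trimethylsilyl)hex-5-yn-2-ol, via 3-lithio-1-(trimethylsilyl)propyne 3 (not isolated)
Conditions: 2, n-BuLi, THF, −78 to −20 °C; then 1, BF3·OEt2, −78 °C; H2O
Reagents that add atoms: none
Why: Propargylic lithiation followed by BF3-promoted SN2 epoxide opening at the unhindered CH2 of 1 gives the alkynol, the silyl group suppressing the allenyl pathway, and the (S) centre of the chiral-pool epoxide is not touched.

Step 2
Reactants: 4 (2S)-6-(trimethylsilyl)hex-5-yn-2-ol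
Product: 5 tert-butyldimethyl{[(2S)-6-(trimethylsilyl)hex-5-yn-2-yl]oxy}silane
Conditions: TBSCl, imidazole, DMF, rt
Reagents that add atoms: tert-butyldimethylsilyl chloride, CC(C)(C)[Si](C)(C)Cl
Why: Imidazole-mediated silyl ether protection of the secondary alcohol masks the OH for the later organolithium and Grignard steps.

Step 3
Reactants: 5 tert-butyldimethyl{[(2S)-6-(trimethylsilyl)hex-5-yn-2-yl]oxy}silane
Product: 6 tert-butyl[(2S)-hex-5-yn-2-yloxy]dimethylsilane
Conditions: K2CO3 (cat.), MeOH, rt
Reagents that add atoms: none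
Why: Base-catalysed methanolysis (protodesilylation) cleaves the alkynyl C–Si bond selectively over the O–Si ether and frees the terminal alkyne.

Step 4
Reactants: 7 1-bromo-5-chloropentane; 8 (S)-epichlorohydrin
Product: 10 (2S)-1,8-dichlorooctan-2-ol, via 5-chloropentylmagnesium bromide 9 (not isolated)
Conditions: 7, Mg, THF, 35 °C; then 8, CuI (10 mol%), THF, −40 to 0 °C; H2O
Reagents that add atoms: none
Why: Chemoselective magnesium insertion into the C–Br bond and copper-catalysed Grignard opening of the epoxide at its terminal carbon (SN2) leave the stereocentre of 8 untouched.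

Step 5
Reactants: 10 (2S)-1,8-dichlorooctan-2-ol
Product: 11 (2S)-2-(6-chlorohexyl)oxirane
Conditions: NaOH, H2O/Et2O, rt
Reagents that add atoms: none
Why: Intramolecular Williamson etherification of the chlorohydrin closes the new terminal epoxide without breaking a bond at the stereocentre, and the remote primary chloride is inert.

Step 6
Reactants: 6 tert-butyl[(2S)-hex-5-yn-2-yloxy]dimethylsilane; 11 (2S)-2-(6-chlorohexyl)oxirane
Product: 13 (7S,13S)-13-[(tert-butyldimethylsilyl)oxy]-1-chlorotetradec-9-yn-7-ol, via lithium acetylide 12 (not isolated)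
Conditions: 6, n-BuLi, THF, −78 °C; then BF3·OEt2, 11, −78 °C; H2O
Reagents that add atoms: none
Why: Yamaguchi alkynylation opens the BF3-activated epoxide at its terminal carbon by SN2, the alkyl chloride is inert at −78 °C, and both (S) centres are carried over unchanged.

Step 7
Reactants: 13 (7S,13S)-13-[(tert-butyldimethylsilyl)oxy]-1-chlorotetradec-9-yn-7-ol
Product: 14 (7S,13S)-7,13-bis[(tert-butyldimethylsilyl)oxy]-1-chlorotetradec-9-yne
Conditions: TBSCl, imidazole, DMAP (cat.), DMF, 35 °C
Reagents that add atoms: tert-butyldimethylsilyl chloride, CC(C)(C)[Si](C)(C)Cl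
Why: Silyl ether protection of the homopropargylic alcohol gives a chain with no acidic proton for the Grignard step.

Step 8
Reactants: 15 3,5-dimethoxybenzoyl chloride; 16 N,O-dimethylhydroxylamine hydrochloride
Product: 17 N,3,5-trimethoxy-N-methylbenzamide
Conditions: Et3N, CH2Cl2, 0 °C to rt
Reagents that add atoms: none
Why: Acylation of the hydroxylamine by the acid chloride gives the Weinreb amide, which stops cleanly at the ketone stage in step 9.

Step 9
Reactants: 14 (7S,13S)-7,13-bis[(tert-butyldimethylsilyl)oxy]-1-chlorotetradec-9-yne; 17 N,3,5-trimethoxy-N-methylbenzamide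
Product: 19 (8S,14S)-8,14-bis[(tert-butyldimethylsilyl)oxy]-1-(3,5-dimethoxyphenyl)pentadec-10-yn-1-one, via alkylmagnesium chloride 18 (not isolated)
Conditions: 14, Mg turnings (I2 cat.), THF, 60 °C; then 17, THF, 0 °C; H2O
Reagents that add atoms: none
Why: Weinreb ketone synthesis, in which the primary Grignard reagent adds once to give a stable magnesium chelate that collapses to the aryl ketone on work-up while the silyl ethers and internal alkyne are inert.

Step 10
Reactants: 19 (8S,14S)-8,14-bis[(tert-butyldimethylsilyl)oxy]-1-(3,5-dimethoxyphenyl)pentadec-10-yn-1-one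
Product: 20 (1S,8S,14S)-8,14-bis[(tert-butyldimethylsilyl)oxy]-1-(3,5-dimethoxyphenyl)pentadec-10-yn-1-ol
Conditions: RuCl(p-cymene)[(S,S)-TsDPEN] (1 mol%), HCO2H/Et3N (5:2), CH2Cl2, 30 °C
Reagents that add atoms: none
Why: Noyori–Ikariya asymmetric transfer hydrogenation delivers hydride to the Re face of the aryl alkyl ketone through the CH/π-organised six-membered transition state, giving the (S) benzylic alcohol as for acetophenone-type substrates without reducing the alkyne.

Step 11
Reactants: 20 (1S,8S,14S)-8,14-bis[(tert-butyldimethylsilyl)oxy]-1-(3,5-dimethoxyphenyl)pentadec-10-yn-1-ol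
Product: 21 (1S,8S,14S)-1-(2-bromo-3,5-dimethoxyphenyl)-8,14-bis[(tert-butyldimethylsilyl)oxy]pentadec-10-yn-1-ol
Conditions: NBS (1.0 equiv), MeCN, −20 to 0 °C, dark
Reagents that add atoms: N-bromosuccinimide, O=C1CCC(=O)N1Br
Why: Electrophilic aromatic bromination occurs para to one methoxy and ortho to the other (the two such positions are equivalent), not at the position flanked by both methoxy groups, and is much faster than any reaction of the alkyne.

Step 12
Reactants: 21 (1S,8S,14S)-1-(2-bromo-3,5-dimethoxyphenyl)-8,14-bis[(tert-butyldimethylsilyl)oxy]pentadec-10-yn-1-ol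
Product: 22 (3S)-3-{(7S,13S)-7,13-bis[(tert-butyldimethylsilyl)oxy]tetradec-9-yn-1-yl}-5,7-dimethoxy-2-benzofuran-1(3H)-one
Conditions: Pd(OAc)2 (5 mol%), Xantphos (6 mol%), Et3N, CO (1 atm), toluene, 100 °C
Reagents that add atoms: carbon monoxide, [C-]#[O+]
Why: Palladium-catalysed carbonylative lactonisation (oxidative addition of zerovalent palladium to Ar–Br, CO insertion, intramolecular alkoxide capture of the acylpalladium) closes the five-membered lactone with the benzylic C–O bond and its (S) configuration intact.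

Step 13
Reactants: 22 (3S)-3-{(7S,13S)-7,13-bis[(tert-butyldimethylsilyl)oxy]tetradec-9-yn-1-yl}-5,7-dimethoxy-2-benzofuran-1(3H)-one
Product: 23 (3S)-3-[(7S,13S)-7,13-dihydroxytetradec-9-yn-1-yl]-5,7-dimethoxy-2-benzofuran-1(3H)-one
Conditions: HF·pyridine, pyridine/THF, 0 °C to rt
Reagents that add atoms: none
Why: Fluoride-mediated silyl ether cleavage under buffered, non-basic conditions frees both alcohols without epimerising C3, opening the lactone or hydrating the alkyne.

Step 14
Reactants: 23 (3S)-3-[(7S,13S)-7,13-dihydroxytetradec-9-yn-1-yl]-5,7-dimethoxy-2-benzofuran-1(3H)-one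
Product: 26 (3S)-5,7-dimethoxy-3-{6-[(2S,5S,7S)-7-methyl-1,6-dioxaspiro[4.4]nonan-2-yl]hexyl}-2-benzofuran-1(3H)-one, via exocyclic enol ether 24 (not isolated), via oxocarbenium ion 25 (not isolated)
Conditions: (Ph3P)AuMe (5 mol%), acid A (10 mol%), 4 Å MS, toluene, −20 °C; then Et3N
Reagents that add atoms: none
Why: Proposed new method: chiral-anion gold relay spiroketalisation, in which protonolysis of (Ph3P)AuMe by acid A gives the ion pair of [(Ph3P)Au]+ and the confined imidodiphosphate, the monovalent gold centre π-activates the C9'≡C10' alkyne for anti 5-exo-dig attack by the C13' hydroxyl (closing ring B) and protodeauration releases (Z)-enol ether 24, the remaining free acid A then protonates C9' to give oxocarbenium 25 as a contact ion pair in toluene, and the C7' hydroxyl, hydrogen-bonded to a phosphoryl oxygen of the anion, closes ring A on the face syn to the ring B methyl under kinetic control (the acid is too weak to re-ionise the product at −20 °C), which sets the (5S) spiro centre that substrate bias and thermodynamics leave near 1:1; the closest known reaction types are achiral gold-catalysed cycloisomerisation of alkynediols to spiroketals, confined Brønsted acid-catalysed asymmetric spiroacetalisation of preformed hydroxy enol ethers, and chiral-counteranion gold hydroalkoxylation of allenes.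

## Compound list

1 | (S)-propylene oxide | C[C@H]1CO1 | starting material
2 | 1-(trimethylsilyl)propyne | CC#C[Si](C)(C)C | starting material
3 | 3-lithio-1-(trimethylsilyl)propyne | [Li]CC#C[Si](C)(C)C | intermediate
4 | (2S)-6-(trimethylsilyl)hex-5-yn-2-ol | C[C@H](O)CCC#C[Si](C)(C)C | intermediate
5 | tert-butyldimethyl{[(2S)-6-(trimethylsilyl)hex-5-yn-2-yl]oxy}silane | C[C@H](O[Si](C)(C)C(C)(C)C)CCC#C[Si](C)(C)C | intermediate
6 | tert-butyl[(2S)-hex-5-yn-2-yloxy]dimethylsilane | C[C@H](O[Si](C)(C)C(C)(C)C)CCC#C | intermediate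
7 | 1-bromo-5-chloropentane | ClCCCCCBr | starting material
8 | (S)-epichlorohydrin | ClC[C@@H]1CO1 | starting material
9 | 5-chloropentylmagnesium bromide | ClCCCCC[Mg]Br | intermediate
10 | (2S)-1,8-dichlorooctan-2-ol | ClCCCCCC[C@H](O)CCl | intermediate
11 | (2S)-2-(6-chlorohexyl)oxirane | ClCCCCCC[C@H]1CO1 | intermediate
12 | lithium acetylide of 6, [(5S)-5-(tert-butyldimethylsilyloxy)hex-1-yn-1-yl]lithium | C[C@H](O[Si](C)(C)C(C)(C)C)CCC#C[Li] | intermediate
13 | (7S,13S)-13-[(tert-butyldimethylsilyl)oxy]-1-chlorotetradec-9-yn-7-ol | ClCCCCCC[C@H](O)CC#CCC[C@H](C)O[Si](C)(C)C(C)(C)C | intermediate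
14 | (7S,13S)-7,13-bis[(tert-butyldimethylsilyl)oxy]-1-chlorotetradec-9-yne | ClCCCCCC[C@H](O[Si](C)(C)C(C)(C)C)CC#CCC[C@H](C)O[Si](C)(C)C(C)(C)C | intermediate
15 | 3,5-dimethoxybenzoyl chloride | COc1cc(OC)cc(c1)C(Cl)=O | starting material
16 | N,O-dimethylhydroxylamine hydrochloride | CNOC.Cl | starting material
17 | N,3,5-trimethoxy-N-methylbenzamide | COc1cc(OC)cc(c1)C(=O)N(C)OC | intermediate
18 | [(7S,13S)-7,13-bis(tert-butyldimethylsilyloxy)tetradec-9-yn-1-yl]magnesium chloride | Cl[Mg]CCCCCC[C@H](O[Si](C)(C)C(C)(C)C)CC#CCC[C@H](C)O[Si](C)(C)C(C)(C)C | intermediate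
19 | (8S,14S)-8,14-bis[(tert-butyldimethylsilyl)oxy]-1-(3,5-dimethoxyphenyl)pentadec-10-yn-1-one | COc1cc(OC)cc(c1)C(=O)CCCCCC[C@H](O[Si](C)(C)C(C)(C)C)CC#CCC[C@H](C)O[Si](C)(C)C(C)(C)C | intermediate
20 | (1S,8S,14S)-8,14-bis[(tert-butyldimethylsilyl)oxy]-1-(3,5-dimethoxyphenyl)pentadec-10-yn-1-ol | COc1cc(OC)cc(c1)[C@@H](O)CCCCCC[C@H](O[Si](C)(C)C(C)(C)C)CC#CCC[C@H](C)O[Si](C)(C)C(C)(C)C | intermediate
21 | (1S,8S,14S)-1-(2-bromo-3,5-dimethoxyphenyl)-8,14-bis[(tert-butyldimethylsilyl)oxy]pentadec-10-yn-1-ol | COc1cc(OC)c(Br)c(c1)[C@@H](O)CCCCCC[C@H](O[Si](C)(C)C(C)(C)C)CC#CCC[C@H](C)O[Si](C)(C)C(C)(C)C | intermediate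
22 | (3S)-3-{(7S,13S)-7,13-bis[(tert-butyldimethylsilyl)oxy]tetradec-9-yn-1-yl}-5,7-dimethoxy-2-benzofuran-1(3H)-one | COc1cc(OC)c2c(c1)[C@H](CCCCCC[C@H](O[Si](C)(C)C(C)(C)C)CC#CCC[C@H](C)O[Si](C)(C)C(C)(C)C)OC2=O | intermediate
23 | (3S)-3-[(7S,13S)-7,13-dihydroxytetradec-9-yn-1-yl]-5,7-dimethoxy-2-benzofuran-1(3H)-one | COc1cc(OC)c2c(c1)[C@H](CCCCCC[C@H](O)CC#CCC[C@H](C)O)OC2=O | intermediate
24 | (3S)-3-{(7S,9Z)-7-hydroxy-9-[(5S)-5-methyloxolan-2-ylidene]nonyl}-5,7-dimethoxy-2-benzofuran-1(3H)-one | COc1cc(OC)c2c(c1)[C@H](CCCCCC[C@H](O)C/C=C3/CC[C@H](C)O3)OC2=O | intermediate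
25 | oxocarbenium ion from protonation of 24 at C9': (5S)-5-methyl-4,5-dihydro-3H-furan-1-ium carrying at C2 the (3S)-3-hydroxy-9-[(1S)-4,6-dimethoxy-3-oxo-1,3-dihydro-2-benzofuran-1-yl]nonyl chain (counter-ion: imidodiphosphate of acid A) | COc1cc(OC)c2c(c1)[C@H](CCCCCC[C@H](O)CCC3=[O+][C@@H](C)CC3)OC2=O | intermediate
26 | (3S)-5,7-dimethoxy-3-{6-[(2S,5S,7S)-7-methyl-1,6-dioxaspiro[4.4]nonan-2-yl]hexyl}-2-benzofuran-1(3H)-one | COc1cc(OC)c2c(c1)[C@H](CCCCCC[C@H]1CC[C@]3(CC[C@H](C)O3)O1)OC2=O | target

## Step count and risk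

Total step count: 14. Longest linear sequence: 11 steps (1, 2, 3, 6, 7, 9, 10, 11, 12, 13, 14).

The three steps most likely to fail:

**Step 14 (the proposed new step).** The risks are an uncontrolled background cyclisation by gold alone, low activity of the gold imidodiphosphate towards the internal alkyne at low temperature, or the wrong facial sense. The fallback uses known chemistry and gives up catalyst control. It sets out from 23, which is cycloisomerised with AuCl (5 mol%) in CH2Cl2 at rt and then equilibrated with PPTS. This gives the thermodynamic, roughly 1:1 mixture of 26 and its spiro epimer, (3S)-5,7-dimethoxy-3-{6-[(2S,5R,7S)-7-methyl-1,6-dioxaspiro[4.4]nonan-2-yl]hexyl}-2-benzofuran-1(3H)-one F1. The two are separated by preparative HPLC on silica, and F1 is returned to the 1:1 mixture with PPTS in CH2Cl2 and recycled. The fallback comes back to the route at 26.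

**Step 9.** Magnesium insertion into the functionalised primary chloride may be sluggish or give Wurtz coupling. The fallback replaces the Grignard/Weinreb addition by a palladium-catalysed acyl cross-coupling. It sets out from 14, which is converted with NaI in refluxing acetone into the iodide (7S,13S)-7,13-bis[(tert-butyldimethylsilyl)oxy]-1-iodotetradec-9-yne F2. Zn dust with LiCl in THF at 40 °C then gives the alkylzinc iodide [(7S,13S)-7,13-bis(tert-butyldimethylsilyloxy)tetradec-9-yn-1-yl]zinc iodide F3. This is coupled with acid chloride 15 under Pd(PPh3)4 catalysis in THF at rt (Negishi acylation). The fallback comes back to the route at 19 and makes amide 17 unnecessary.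

**Step 12.** Oxidative addition into the hindered, electron-rich aryl bromide may be slow, and the alkyne could interfere with acylpalladium species at 100 °C. The fallback replaces palladium carbonylation by an anionic cyclisation in which the carbonyl carbon comes from a carbamate. It sets out from 21, which is carbamoylated with NaH and diethylcarbamoyl chloride in THF to the carbamate (1S,8S,14S)-1-(2-bromo-3,5-dimethoxyphenyl)-8,14-bis[(tert-butyldimethylsilyl)oxy]pentadec-10-yn-1-yl diethylcarbamate F4. Treatment with t-BuLi (2.1 equiv) in THF at −78 °C effects bromine–lithium exchange to the aryllithium (1S,8S,14S)-8,14-bis[(tert-butyldimethylsilyl)oxy]-1-(2-lithio-3,5-dimethoxyphenyl)pentadec-10-yn-1-yl diethylcarbamate F5. F5 attacks its own carbamate carbonyl (Parham-type cyclisation) and expels lithium diethylamide. The fallback comes back to the route at 22.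

## Further compounds

F1 | step 14 | (3S)-5,7-dimethoxy-3-{6-[(2S,5R,7S)-7-methyl-1,6-dioxaspiro[4.4]nonan-2-yl]hexyl}-2-benzofuran-1(3H)-one | COc1cc(OC)c2c(c1)[C@H](CCCCCC[C@H]1CC[C@@]3(CC[C@H](C)O3)O1)OC2=O
F2 | step 9 | (7S,13S)-7,13-bis[(tert-butyldimethylsilyl)oxy]-1-iodotetradec-9-yne | ICCCCCC[C@H](O[Si](C)(C)C(C)(C)C)CC#CCC[C@H](C)O[Si](C)(C)C(C)(C)C
F3 | step 9 | [(7S,13S)-7,13-bis(tert-butyldimethylsilyloxy)tetradec-9-yn-1-yl]zinc iodide | I[Zn]CCCCCC[C@H](O[Si](C)(C)C(C)(C)C)CC#CCC[C@H](C)O[Si](C)(C)C(C)(C)C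
F4 | step 12 | (1S,8S,14S)-1-(2-bromo-3,5-dimethoxyphenyl)-8,14-bis[(tert-butyldimethylsilyl)oxy]pentadec-10-yn-1-yl diethylcarbamate | COc1cc(OC)c(Br)c(c1)[C@@H](OC(=O)N(CC)CC)CCCCCC[C@H](O[Si](C)(C)C(C)(C)C)CC#CCC[C@H](C)O[Si](C)(C)C(C)(C)C
F5 | step 12 | (1S,8S,14S)-8,14-bis[(tert-butyldimethylsilyl)oxy]-1-(2-lithio-3,5-dimethoxyphenyl)pentadec-10-yn-1-yl diethylcarbamate | COc1cc(OC)c([Li])c(c1)[C@@H](OC(=O)N(CC)CC)CCCCCC[C@H](O[Si](C)(C)C(C)(C)C)CC#CCC[C@H](C)O[Si](C)(C)C(C)(C)C
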